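The route rests on reading the tetrahydrofuran ring (O, C8, C9, C10, C11) as a cut-open 7-oxanorbornene: C7 on C8 and C12 on C11 are cis across the ring oxygen, while the C9 and C10 substituents are trans. An enantioselective Diels-Alder reaction of furan-2-yl methacrylate with benzyl (E)-4-oxopent-2-enoate therefore forms C8-C9 and C10-C11 and sets all four ring stereocentres at once, with the future spirolactone acyl group already on C11. Ring-rearrangement metathesis then cuts C7=C12 and closes the butenolide; a lactone alkyne, amine condensation with 5-endo-dig closure, and C9a hydroxylation of the resulting 3-hydroxypyrrole finish the skeleton.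

Key step: step 3

Remark on numbering: alkaloid numbering is used throughout (C1 to C3 and N4 in the pyrrolinone, C5 to C7 the chain, C8, C9, C10 and spiro C11 in the tetrahydrofuran, C9a the hemiaminal carbon, C12 to C14 the spirolactone, C16 and C17 the ethyl group, C18 to C21 the side lactone).

Assumption: the (R)-configured oxazaborolidinium catalyst is taken to expose the face of the ketone-bound dienophile that leads to 6; should the induction prove opposite, the (S)-catalyst is used with no other change.

Step 1
Reactants: 1 furan-2(5H)-one; 2 methacryloyl chloride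
Product: 3 furan-2-yl methacrylate
Conditions: Et3N, BHT (trace), CH2Cl2, 0 °C
Reagents that add atoms: none
Why: Et3N generates the 2-furanolate (the dienolate of the butenolide), which is O-acylated by the acid chloride because that restores the aromatic furan (O-acylation of a dienolate, the reaction type that also gives 2-acetoxyfuran and 2-silyloxyfurans); no stereocentre is formed.

Step 2
Reactants: 4 (E)-4-oxopent-2-enoic acid
Product: 5 benzyl (E)-4-oxopent-2-enoate
Conditions: BnBr, NaHCO3, DMF, rt
Reagents that add atoms: benzyl bromide, BrCc1ccccc1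
Why: Carboxylate SN2 alkylation under weakly basic hydrogencarbonate conditions esterifies the acid without touching the base-sensitive E-enone; no stereocentre is formed.

Step 3
Reactants: 3 furan-2-yl methacrylate; 5 benzyl (E)-4-oxopent-2-enoate
Product: 6 benzyl 3-endo-acetyl-4-(methacryloyloxy)-7-oxabicyclo[2.2.1]hept-5-ene-2-exo-carboxylate (acetyl on C10, ester on C9, C8 to C11 configured as in the target)
Conditions: (R)-3,3-diphenyl-1-(o-tolyl)tetrahydro-1H,3H-pyrrolo[1,2-c][1,3,2]oxazaborole N-protonated by HNTf2 (20 mol %), 3 (1.5 equiv), CH2Cl2, -78 to -60 °C; pH 7 buffer, cold work-up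
Reagents that add atoms: none
Why: The cationic boron Lewis acid binds the ketone oxygen of 5, the more basic of its two carbonyl groups, and the normal-demand, strongly asynchronous [4+2] cycloaddition starts with bonding of furan C5 of 3 (the future C8) to the enone beta carbon (C9), after which the alpha carbon (C10) closes on the acyloxy-bearing furan C2 (C11), a stepwise Michael-then-closure course ending in the same bicycle. The closest known reaction types are oxazaborolidinium-catalysed Diels-Alder reactions of furan with acrylates and enones and the cycloadditions of 2-acetoxyfuran with activated alkenes. The six-membered carbocycle C8-C9-C10-C11-C12=C7 closes by suprafacial cycloaddition, which turns the furan into the oxygen-bridged tetrahydrofuran ring (O, C8, C9, C10, C11) of a 7-oxabicyclo[2.2.1]heptene. C9 and C10 are trans because the E geometry of 5 is carried over, the complexed ketone takes the endo position so that the future ethyl carbon sits on the face of the C7=C12 bridge and the ester is exo, C8 and C11 are tied together by the bicycle (C7 and C12 cis), and the absolute sense of all four centres comes from the diphenylprolinol-derived ligand shielding one face of the bound enone. The step needs regio-, endo- and facial selectivity: the first is secured by matching the acyloxy donor (nucleophilic C5 terminus) with ketone rather than ester activation, the second by the endo preference of the Lewis acid-bound ketone and the third by the catalyst, while the methacrylate alkene is too poor a dienophile to interfere and loss of carboxylate beta to the ketone would need a bridgehead alkene. Cycloreversion and base-induced opening of the oxygen bridge are avoided by cold, neutral handling and immediate use in step 4.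

Step 4
Reactants: 6 Diels-Alder adduct
Product: 7 N-tosylhydrazone of 6 at the acetyl carbon
Conditions: TsNHNH2 (1.05 equiv), MgSO4, THF, 0 °C to rt
Reagents that add atoms: p-toluenesulfonyl hydrazide, Cc1ccc(cc1)S(=O)(=O)NN
Why: Condensation of the unhindered methyl ketone with the sulfonyl hydrazide (tosylhydrazone formation) under neutral, dehydrating conditions masks the ketone at once, which removes the activating group that favours cycloreversion and enolisation toward C10; no stereocentre is formed or touched.

Step 5
Reactants: 7 tosylhydrazone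
Product: 9 benzyl 3-endo-ethyl-4-(methacryloyloxy)-7-oxabicyclo[2.2.1]hept-5-ene-2-exo-carboxylate, via alkyldiazene 8 (not isolated)
Conditions: catecholborane, CHCl3, 0 °C; then NaOAc·3H2O, rt to 40 °C
Reagents that add atoms: none
Why: Caglioti-type deoxygenation in its mild catecholborane variant: hydride adds to the C=N bond, acetate triggers loss of sulfinate to the alkyldiazene 8 and extrusion of N2 leaves the CH2 of the ethyl group, while both esters and both alkenes are inert to catecholborane at this temperature and C10 cannot epimerise once the ketone is gone.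

Step 6
Reactants: 9 ethyl oxanorbornene
Product: 11 benzyl 9-ethyl-3-methyl-2-oxo-7-vinyl-1,6-dioxaspiro[4.4]non-3-ene-8-carboxylate (spiro-butenolide on C11; vinyl on C8), via ring-opened triene 10 (not isolated)
Conditions: second-generation Hoveyda-Grubbs catalyst RuCl2(H2IMes)(=CH-C6H4-2-OiPr) (5 mol %), ethylene (1 atm), CH2Cl2, rt; then Ar purge, 40 °C
Reagents that add atoms: ethylene, C=C
Why: Ring-rearrangement metathesis (ring-opening then ring-closing metathesis): strain release drives ethenolysis of the C7=C12 bridge to triene 10, whose C12 vinyl group then closes with the methacrylate alkene to the five-membered butenolide with loss of ethylene, so the temporary carbocycle is exchanged for the spirolactone while C8, C9, C10 and C11 stay untouched.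

Step 7
Reactants: 11 spiro-butenolide with C8 vinyl; 12 tert-butyl allylcarbamate
Product: 13 benzyl 7-[(E)-3-(tert-butoxycarbonylamino)prop-1-enyl]-9-ethyl-3-methyl-2-oxo-1,6-dioxaspiro[4.4]non-3-ene-8-carboxylate
Conditions: RuCl2(H2IMes)(=CH-C6H4-2-OiPr) (5 mol %), 12 (3 equiv), CH2Cl2, 40 °C
Reagents that add atoms: none
Why: Olefin cross metathesis of the monosubstituted C8 vinyl group with an excess of the readily dimerising allyl carbamate; the trisubstituted, electron-poor butenolide alkene does not engage the ruthenium carbene, and the alkene geometry is irrelevant because the alkene is hydrogenated in step 10.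

Step 8
Reactants: 13 allylic carbamate
Product: 15 C12 alcohol (saturated hydroxy spirolactone; OH on the face of the ring oxygen; C13 methyl trans to OH), via pinacol boronate 14 (not isolated)
Conditions: B2pin2, CuCl (5 mol %), DPEphos (5 mol %), NaOtBu (5 mol %), MeOH (2 equiv), THF, 0 °C to rt; then NaBO3·4H2O, THF/H2O, 0 °C to rt
Reagents that add atoms: sodium perborate (NaBO3·4H2O), [Na+].[Na+].O[B-]1(O)OO[B-](O)(O)OO1
Why: Copper-catalysed conjugate borylation of the butenolide followed by oxidation of the C-B bond with retention: the boryl copper species should add to C12 on the face of the tetrahydrofuran oxygen, away from C10 and its cis ethyl group, syn protodemetalation by methanol places H13 cis to boron and hence the methyl trans (also the more stable arrangement, so any epimerisation converges), and the isolated chain alkene and the carbamate are not substrates for boryl copper.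

Step 9
Reactants: 15 C12 alcohol
Product: 16 C12 triethylsilyl ether of 15
Conditions: Et3SiCl, imidazole, DMAP (cat.), DMF, 0 °C to rt
Reagents that add atoms: chlorotriethylsilane, CC[Si](Cl)(CC)CC
Why: Imidazole-promoted silyl ether formation shields the C12 hydroxyl from the chloroformate of step 11 and the zinc reagent of step 19, the carbamate N-H being unreactive under these conditions.

Step 10
Reactants: 16 silyl ether
Product: 17 C9 carboxylic acid with saturated C5 to C7 chain (Boc-amine, C12 silyl ether)
Conditions: H2 (1 atm), palladium on carbon (Pd/C, 10 wt %), EtOAc, rt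
Reagents that add atoms: none
Why: Heterogeneous catalytic hydrogenation saturates the C6=C7 alkene and hydrogenolyses the benzyl ester in the same operation, while ethyl acetate as solvent keeps the triethylsilyl ether, the Boc group and the acyloxy ketal intact; no stereocentre is affected.

Step 11
Reactants: 17 C9 carboxylic acid
Product: 19 diazomethyl ketone at C9, via mixed anhydride 18 (not isolated)
Conditions: iBuOCOCl, N-methylmorpholine, THF, -15 °C; then CH2N2, Et2O, -15 to 0 °C
Reagents that add atoms: diazomethane, C=[N+]=[N-]
Why: Activation as the mixed carbonic anhydride 18 and C-acylation of diazomethane (first stage of the Arndt-Eistert protocol) gives the diazoketone under near-neutral conditions, and C9 is not at risk because its all-trans arrangement is already the stable one.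

Step 12
Reactants: 19 diazoketone
Product: 20 keto aldehyde (C9a ketone, C1 aldehyde)
Conditions: dimethyldioxirane (dried acetone solution), CH2Cl2, -20 to 0 °C; toluene azeotrope, used at once
Reagents that add atoms: dimethyldioxirane, CC1(C)OO1
Why: Dimethyldioxirane transfers oxygen to the diazo carbon and N2 departs, the established conversion of alpha-diazoketones into alpha-keto aldehydes under neutral conditions; the carbamate, silyl ether and lactone are inert to the reagent at this temperature.

Step 13
Reactants: 21 (S)-5-(hydroxymethyl)dihydrofuran-2(3H)-one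
Product: 22 (S)-5-[(tert-butyldiphenylsilyloxy)methyl]dihydrofuran-2(3H)-one
Conditions: tBuPh2SiCl, imidazole, DMF, rt
Reagents that add atoms: tert-butyl(chloro)diphenylsilane, CC(C)(C)[Si](Cl)(c1ccccc1)c1ccccc1
Why: Imidazole-promoted silylation of the primary alcohol installs a bulky group that later steers the hydrogenation; the stereocentre is untouched.

Step 14
Reactants: 22 silyl-protected lactone
Product: 26 (S)-5-[(tert-butyldiphenylsilyloxy)methyl]-3-methylenedihydrofuran-2(3H)-one, via lithium enolate 23 (not isolated), via Mannich base 24 (not isolated), via ammonium iodide 25 (not isolated)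
Conditions: LiN(iPr)2, THF, -78 °C; CH2=NMe2+ I-, -78 °C to rt; MeI, MeOH, rt; DBU, CH2Cl2, rt
Reagents that add atoms: Eschenmoser's salt (N,N-dimethylmethyleneiminium iodide), C=[N+](C)C.[I-]
Why: Alpha-methylenation by Mannich reaction of the lithium enolate 23 with Eschenmoser's salt, exhaustive N-methylation of 24 and Hofmann-type elimination of trimethylamine from 25; C5 is not enolisable and keeps its configuration.

Step 15
Reactants: 26 alpha-methylene lactone
Product: 27 (3S,5S)-5-[(tert-butyldiphenylsilyloxy)methyl]-3-methyldihydrofuran-2(3H)-one (cis)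
Conditions: H2 (1 atm), rhodium on alumina (Rh/Al2O3, 5 wt %), EtOAc, rt
Reagents that add atoms: none
Why: Heterogeneous hydrogenation delivers hydrogen to the exocyclic alkene from the face opposite the bulky silyloxymethyl group at C5, so the new methyl group ends cis to that group, which is the (3S,5S) lactone; rhodium is chosen because it isomerises the alkene into the ring less readily than palladium.

Step 16
Reactants: 27 cis methyl lactone
Product: 28 (3S,5S)-5-(hydroxymethyl)-3-methyldihydrofuran-2(3H)-one
Conditions: Bu4NF, AcOH, THF, 0 °C to rt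
Reagents that add atoms: none
Why: Fluoride-induced desilylation buffered with acetic acid frees the primary alcohol without base-induced epimerisation at C3 or translactonisation.

Step 17
Reactants: 28 hydroxymethyl lactone
Product: 29 (2S,4S)-4-methyl-5-oxotetrahydrofuran-2-carbaldehyde
Conditions: Dess-Martin periodinane, CH2Cl2, 0 °C to rt; used crude
Reagents that add atoms: none
Why: Dess-Martin oxidation of the primary alcohol under neutral conditions gives the alpha-acyloxy aldehyde without epimerising the adjacent centre.

Step 18
Reactants: 29 lactone aldehyde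
Product: 30 (3S,5S)-5-ethynyl-3-methyldihydrofuran-2(3H)-one
Conditions: dimethyl (1-diazo-2-oxopropyl)phosphonate, K2CO3, MeOH, 0 °C to rt; work-up at pH 4
Reagents that add atoms: dimethyl (1-diazo-2-oxopropyl)phosphonate, CC(=O)C(=[N+]=[N-])P(=O)(OC)OC
Why: Ohira-Bestmann variant of the Seyferth-Gilbert homologation: methanolysis of the reagent gives the dimethyl (diazomethyl)phosphonate anion, which adds to the aldehyde, loses dimethyl phosphate and N2 and rearranges by 1,2-hydrogen shift to the terminal alkyne under carbonate conditions mild enough for alpha-oxygenated aldehydes, and the mildly acidic work-up recloses any lactone opened by methanol.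

Step 19
Reactants: 20 keto aldehyde; 30 (3S,5S)-5-ethynyl-3-methyldihydrofuran-2(3H)-one
Product: 32 alpha-hydroxy propargyl ketone (C9a ketone; C1 carbinol as both epimers), via alkynylzinc triflate 31 (not isolated)
Conditions: Zn(OTf)2, Et3N, toluene, rt; then 20, 0 °C to rt
Reagents that add atoms: none
Why: Amine/zinc triflate alkynylation of aldehydes (Carreira conditions, without a chiral ligand because C1 is erased later): the alkynylzinc species 31 formed in the flask adds to the aldehyde, which is far more electrophilic than the neighbouring ketone, under conditions too weakly basic to enolise the lactones, and retro-oxa-Michael opening of the tetrahydrofuran from C9 would be the reverse of a disfavoured 5-endo-trig closure; both C1 epimers are expected and both are used.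

Step 20
Reactants: 32 alpha-hydroxy propargyl ketone
Product: 33 ammonium trifluoroacetate of the amino ketone with free C12 hydroxyl
Conditions: CF3CO2H/CH2Cl2/H2O (10:10:1), 0 °C to rt; evaporation, toluene azeotrope
Reagents that add atoms: trifluoroacetic acid, OC(=O)C(F)(F)F
Why: Acidolysis removes the Boc group (as isobutene and CO2) and aqueous acid hydrolyses the triethylsilyl ether, while the amine stays protonated so that it cannot condense prematurely and the propargylic carbinol cannot ionise next to the ketone (no Meyer-Schuster shift).

Step 21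
Reactants: 33 ammonium trifluoroacetate
Product: 36 3-hydroxypyrrole form of the pyrrolo[1,2-a]azepine (tautomer of the C9a-H pyrrolin-1-one), via cyclic imine 34 (not isolated), via amino ynone 35 (not isolated)
Conditions: Et3N (1.05 equiv), 4 Å molecular sieves, (CH2Cl)2, rt; then AgOTf (10 mol %), rt to 40 °C, Ar, dark; used without delay
Reagents that add atoms: none
Why: On neutralisation the amine condenses with the C9a ketone to the seven-membered imine 34, ammonium-catalysed tautomerisation through the enaminol moves the carbonyl to C1 (Heyns rearrangement, the intramolecular counterpart of the Voigt amination) to give the alpha-amino ynone 35, and silver-assisted 5-endo-dig addition of nitrogen to C3 (known for alpha-amino ynones) closes the pyrrolinone, which tautomerises to the 3-hydroxypyrrole; the silver salt is added only after imine formation because the ketone oxygen would otherwise close a furan, and the C1 and C9a centres are erased.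

Step 22
Reactants: 36 3-hydroxypyrrole
Product: 37 target CNP0182700.1
Conditions: dimethyldioxirane (1.0 equiv), acetone/CH2Cl2, -78 °C
Reagents that add atoms: dimethyldioxirane, CC1(C)OO1
Why: Electrophilic oxygen transfer from the dioxirane to C9a, the most nucleophilic carbon of the 3-hydroxypyrrole (the position at which pyrrol-3(2H)-ones and indoxyls are hydroxylated even by air), gives after opening of the epoxide the vinylogous amide, and the reagent should approach on the face carrying H9, opposite C10 with its ethyl and spirolactone, which sets C9a with OH syn to H9.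

Compound list
1 | furan-2(5H)-one | O=C1C=CCO1 | starting material
2 | methacryloyl chloride | C=C(C)C(=O)Cl | starting material
3 | furan-2-yl methacrylate | C=C(C)C(=O)Oc1ccco1 | intermediate
4 | (E)-4-oxopent-2-enoic acid | CC(=O)/C=C/C(=O)O | starting material
5 | benzyl (E)-4-oxopent-2-enoate | CC(=O)/C=C/C(=O)OCc1ccccc1 | intermediate
6 | benzyl 3-endo-acetyl-4-(methacryloyloxy)-7-oxabicyclo[2.2.1]hept-5-ene-2-exo-carboxylate | CC(=O)[C@H]1[C@H](C(=O)OCc3ccccc3)[C@@H]2O[C@@]1(OC(=O)C(C)=C)C=C2 | intermediate
7 | N-tosylhydrazone of 6 | CC(=NNS(=O)(=O)c1ccc(C)cc1)[C@H]1[C@H](C(=O)OCc3ccccc3)[C@@H]2O[C@@]1(OC(=O)C(C)=C)C=C2 | intermediate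
8 | alkyldiazene (1-diazenylethyl on C10) | CC(N=N)[C@H]1[C@H](C(=O)OCc3ccccc3)[C@@H]2O[C@@]1(OC(=O)C(C)=C)C=C2 | intermediate
9 | benzyl 3-endo-ethyl-4-(methacryloyloxy)-7-oxabicyclo[2.2.1]hept-5-ene-2-exo-carboxylate | CC[C@H]1[C@H](C(=O)OCc3ccccc3)[C@@H]2O[C@@]1(OC(=O)C(C)=C)C=C2 | intermediate
10 | benzyl 4-ethyl-5-(methacryloyloxy)-2,5-divinyltetrahydrofuran-3-carboxylate (vinyl groups cis, C8/C9/C10 all-trans) | CC[C@H]1[C@H](C(=O)OCc3ccccc3)[C@@H](C=C)O[C@@]1(OC(=O)C(C)=C)C=C | intermediate
11 | benzyl 9-ethyl-3-methyl-2-oxo-7-vinyl-1,6-dioxaspiro[4.4]non-3-ene-8-carboxylate (butenolide CH and vinyl cis across the ring oxygen) | CC[C@H]1[C@H](C(=O)OCc3ccccc3)[C@@H](C=C)O[C@]12OC(=O)C(C)=C2 | intermediate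
12 | tert-butyl allylcarbamate | C=CCNC(=O)OC(C)(C)C | starting material
13 | benzyl 7-[(E)-3-(tert-butoxycarbonylamino)prop-1-enyl]-9-ethyl-3-methyl-2-oxo-1,6-dioxaspiro[4.4]non-3-ene-8-carboxylate | CC[C@H]1[C@H](C(=O)OCc3ccccc3)[C@@H](/C=C/CNC(=O)OC(C)(C)C)O[C@]12OC(=O)C(C)=C2 | intermediate
14 | C12 pinacol boronate of the saturated spirolactone (boron syn to the ring oxygen, C13 methyl trans) | CC[C@H]1[C@H](C(=O)OCc3ccccc3)[C@@H](/C=C/CNC(=O)OC(C)(C)C)O[C@]12OC(=O)[C@H](C)[C@H]2B4OC(C)(C)C(C)(C)O4 | intermediate
15 | C12 alcohol (benzyl ester, allylic carbamate) | CC[C@H]1[C@H](C(=O)OCc3ccccc3)[C@@H](/C=C/CNC(=O)OC(C)(C)C)O[C@]12OC(=O)[C@H](C)[C@H]2O | intermediate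
16 | C12 triethylsilyl ether of 15 | CC[C@H]1[C@H](C(=O)OCc3ccccc3)[C@@H](/C=C/CNC(=O)OC(C)(C)C)O[C@]12OC(=O)[C@H](C)[C@H]2O[Si](CC)(CC)CC | intermediate
17 | C9 carboxylic acid with 3-(Boc-amino)propyl chain and C12 silyl ether | CC[C@H]1[C@H](C(=O)O)[C@@H](CCCNC(=O)OC(C)(C)C)O[C@]12OC(=O)[C@H](C)[C@H]2O[Si](CC)(CC)CC | intermediate
18 | mixed isobutyl carbonic anhydride of 17 | CC[C@H]1[C@H](C(=O)OC(=O)OCC(C)C)[C@@H](CCCNC(=O)OC(C)(C)C)O[C@]12OC(=O)[C@H](C)[C@H]2O[Si](CC)(CC)CC | intermediate
19 | diazomethyl ketone at C9 | CC[C@H]1[C@H](C(=O)C=[N+]=[N-])[C@@H](CCCNC(=O)OC(C)(C)C)O[C@]12OC(=O)[C@H](C)[C@H]2O[Si](CC)(CC)CC | intermediate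
20 | keto aldehyde (C9a ketone, C1 aldehyde) | CC[C@H]1[C@H](C(=O)C=O)[C@@H](CCCNC(=O)OC(C)(C)C)O[C@]12OC(=O)[C@H](C)[C@H]2O[Si](CC)(CC)CC | intermediate
21 | (S)-5-(hydroxymethyl)dihydrofuran-2(3H)-one | OC[C@@H]1CCC(=O)O1 | starting material
22 | (S)-5-[(tert-butyldiphenylsilyloxy)methyl]dihydrofuran-2(3H)-one | CC(C)(C)[Si](OC[C@@H]1CCC(=O)O1)(c1ccccc1)c1ccccc1 | intermediate
23 | lithium enolate of 22 | CC(C)(C)[Si](OC[C@@H]1CC=C(O[Li])O1)(c1ccccc1)c1ccccc1 | intermediate
24 | 3-(dimethylaminomethyl) lactone (Mannich base, C3 epimers) | CC(C)(C)[Si](OC[C@@H]1CC(CN(C)C)C(=O)O1)(c1ccccc1)c1ccccc1 | intermediate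
25 | 3-(trimethylammoniomethyl) lactone iodide | CC(C)(C)[Si](OC[C@@H]1CC(C[N+](C)(C)C)C(=O)O1)(c1ccccc1)c1ccccc1.[I-] | intermediate
26 | (S)-5-[(tert-butyldiphenylsilyloxy)methyl]-3-methylenedihydrofuran-2(3H)-one | CC(C)(C)[Si](OC[C@@H]1CC(=C)C(=O)O1)(c1ccccc1)c1ccccc1 | intermediate
27 | (3S,5S)-5-[(tert-butyldiphenylsilyloxy)methyl]-3-methyldihydrofuran-2(3H)-one | CC(C)(C)[Si](OC[C@@H]1C[C@H](C)C(=O)O1)(c1ccccc1)c1ccccc1 | intermediate
28 | (3S,5S)-5-(hydroxymethyl)-3-methyldihydrofuran-2(3H)-one | OC[C@@H]1C[C@H](C)C(=O)O1 | intermediate
29 | (2S,4S)-4-methyl-5-oxotetrahydrofuran-2-carbaldehyde | O=C[C@@H]1C[C@H](C)C(=O)O1 | intermediate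
30 | (3S,5S)-5-ethynyl-3-methyldihydrofuran-2(3H)-one | C#C[C@@H]1C[C@H](C)C(=O)O1 | intermediate
31 | alkynylzinc triflate of 30 | FC(F)(F)S(=O)(=O)O[Zn]C#C[C@@H]1C[C@H](C)C(=O)O1 | intermediate
32 | alpha-hydroxy propargyl ketone (C1 epimers) | CC[C@H]1[C@H](C(=O)C(O)C#C[C@@H]3C[C@H](C)C(=O)O3)[C@@H](CCCNC(=O)OC(C)(C)C)O[C@]12OC(=O)[C@H](C)[C@H]2O[Si](CC)(CC)CC | intermediate
33 | ammonium trifluoroacetate of the deprotected amino ketone (free C12 OH) | CC[C@H]1[C@H](C(=O)C(O)C#C[C@@H]3C[C@H](C)C(=O)O3)[C@@H](CCC[NH3+])O[C@]12OC(=O)[C@H](C)[C@H]2O.[O-]C(=O)C(F)(F)F | intermediate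
34 | seven-membered cyclic imine (N4=C9a) | CC[C@H]1[C@H]2[C@@H](CCCN=C2C(O)C#C[C@@H]3C[C@H](C)C(=O)O3)O[C@]12OC(=O)[C@H](C)[C@H]2O | intermediate
35 | alpha-amino ynone (C9a-H azepane, C1 ketone) | CC[C@H]1[C@H]2[C@@H](CCCNC2C(=O)C#C[C@@H]3C[C@H](C)C(=O)O3)O[C@]12OC(=O)[C@H](C)[C@H]2O | intermediate
36 | 3-hydroxypyrrole form of the pyrrolo[1,2-a]azepine | CC[C@H]1[C@H]2[C@@H](CCCn3c([C@@H]4C[C@H](C)C(=O)O4)cc(O)c23)O[C@]12OC(=O)[C@H](C)[C@H]2O | intermediate
37 | target CNP0182700.1 | CC[C@H]1[C@H]2[C@@H](CCCN3C([C@@H]4C[C@H](C)C(=O)O4)=CC(=O)[C@@]23O)O[C@]12OC(=O)[C@H](C)[C@H]2O | target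

Total step count: 22.
Longest linear sequence: 15 steps (steps 1, 3 to 12 and 19 to 22; the alkyne branch, steps 13 to 18, joins at step 19).

Steps most likely to fail

Step 3. The catalyst may discriminate the two faces of the bound enone poorly, or the adduct may erode by cycloreversion during a slow catalysed reaction. The fallback gives up asymmetric induction in favour of resolution. It sets out from 3 and 5, which are combined with Me2AlCl in CH2Cl2 at -78 °C; ketone complexation should still direct regiochemistry and the endo position. This gives the racemate, that is 6 together with its mirror image ent-6 F1. The mixture is taken through step 4 to the stable pair of tosylhydrazones, 7 and the mirror-image tosylhydrazone ent-7 F2, which are parted by preparative chromatography on a chiral stationary phase (amylose tris(3,5-dimethylphenylcarbamate)). The route is re-entered at 7.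

Step 21. The ketone oxygen may attack the silver-activated alkyne before the imine has formed, the imine may tautomerise toward C9 with opening of the tetrahydrofuran, or the carbonyl transposition may stall. The fallback closes both rings at the oxidation level of the target and needs no hydroxypyrrole. It sets out from 32, whose C1 carbinol is oxidised with Dess-Martin periodinane to the yne-1,2-dione F3. CF3CO2H/CH2Cl2/H2O then gives the deprotected ammonium trifluoroacetate F4. On neutralisation with NaHCO3 in dilute MeCN the amine adds to the more electrophilic C9a ketone to give the seven-membered carbinolamine F5. Its N-H adds 5-endo-dig to the ynone carbon C3 (AgOTf if needed), which delivers 37 directly, with C9a set under thermodynamic control through reversible carbinolamine formation. The route is re-entered at 37, and step 22 is bypassed as well.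

Step 22. Oxygen may be delivered to the wrong face of the hydroxypyrrole, or the enaminone product may be oxidised further by the strong oxygen donor. The fallback reverses the polarity, so that oxygen enters as a nucleophile. It sets out from 36, which is treated with N-bromosuccinimide (1.0 equiv) and NaHCO3 in THF/H2O at -20 °C. Bromination at the enol carbon gives the C9a bromide F6, which ionises at once to the N-stabilised cation; water adds at C9a and the route is re-entered at 37. Because the hemiaminal can re-ionise, the C9a epimers can equilibrate, so the outcome no longer depends on the face chosen by an electrophilic oxidant.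

Further compounds
F1 | step 3 | ent-6, mirror image of the Diels-Alder adduct | CC(=O)[C@@H]1[C@@H](C(=O)OCc3ccccc3)[C@H]2O[C@]1(OC(=O)C(C)=C)C=C2
F2 | step 3 | ent-7, mirror image of the tosylhydrazone | CC(=NNS(=O)(=O)c1ccc(C)cc1)[C@@H]1[C@@H](C(=O)OCc3ccccc3)[C@H]2O[C@]1(OC(=O)C(C)=C)C=C2
F3 | step 21 | yne-1,2-dione (C9a and C1 ketones; Boc and silyl groups in place) | CC[C@H]1[C@H](C(=O)C(=O)C#C[C@@H]3C[C@H](C)C(=O)O3)[C@@H](CCCNC(=O)OC(C)(C)C)O[C@]12OC(=O)[C@H](C)[C@H]2O[Si](CC)(CC)CC
F4 | step 21 | ammonium trifluoroacetate of the deprotected yne-1,2-dione | CC[C@H]1[C@H](C(=O)C(=O)C#C[C@@H]3C[C@H](C)C(=O)O3)[C@@H](CCC[NH3+])O[C@]12OC(=O)[C@H](C)[C@H]2O.[O-]C(=O)C(F)(F)F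
F5 | step 21 | seven-membered carbinolamine at C9a | CC[C@H]1[C@H]2[C@@H](CCCNC2(O)C(=O)C#C[C@@H]3C[C@H](C)C(=O)O3)O[C@]12OC(=O)[C@H](C)[C@H]2O
F6 | step 22 | C9a bromide of the pyrrolin-1-one | CC[C@H]1[C@H]2[C@@H](CCCN3C([C@@H]4C[C@H](C)C(=O)O4)=CC(=O)C23Br)O[C@]12OC(=O)[C@H](C)[C@H]2O
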